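**Plan**
- Feature: C2 of chromanone ring C (O1, C2, C3, C4, fused to ring A) lies β to the C4 ketone and carries O1, ring B and C8' of the flavonol unit (primed atoms). Ring C is therefore the flavanone ring of a 2'-hydroxychalcone with two aryl groups on its β-carbon.
- Retrosynthetic cuts, in order: O7'–C3 (hemiketal ring F, back to a 3,4-dione), the C3 oxygen, O1–C2 (ring C), C2–C8' (cross-coupling), C3–C4 (acetylide addition).
- Forward: ring A aldehyde and ring B alkyne give an ynone, then a (Z)-β-boryl enone. Suzuki coupling with 8-iodo-tetrabenzylkaempferol gives the (E)-β,β-diaryl enone, and acid frees the 2'-OH. Ring C closes first (key step); C3 is then oxidized; hydrogenolysis frees O7', which closes ring F last.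
- Stereochemistry: C2 is set by a chiral squaramide in the oxa-Michael closure. C3 follows from C2, because the five-membered ring F can only be cis-fused to ring C.

Key step: step 10

Assumption: in step 10 whichever squaramide pseudoenantiomer favours the (R) configuration at C2 is used.

**Step 1**
Reactants: 1 2,4,6-trihydroxybenzaldehyde
Product: 2 2,4-bis(benzyloxy)-6-hydroxybenzaldehyde
Conditions: BnBr (2.05 equiv), K2CO3, DMF, 0 °C to rt
Reagents that add atoms: benzyl bromide, BrCc1ccccc1
Why: Williamson etherification; the 4-OH and one ortho-OH are alkylated first, and the last hydroxyl, locked in a hydrogen bond to the aldehyde, is the least nucleophilic, so two equivalents of benzyl bromide should stop at the dibenzyl ether.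

**Step 2**
Reactants: 2 2,4-bis(benzyloxy)-6-hydroxybenzaldehyde
Product: 3 2,4-bis(benzyloxy)-6-(methoxymethoxy)benzaldehyde
Conditions: NaH, MOMCl, DMF, 0 °C
Reagents that add atoms: chloromethyl methyl ether, COCCl
Why: Williamson-type O-alkylation after full deprotonation of the chelated phenol; the methoxymethyl acetal withstands organolithium, oxidation and cross-coupling conditions and can later be removed by dilute acid beside benzyl ethers.

**Step 3**
Reactants: 3 2,4-bis(benzyloxy)-6-(methoxymethoxy)benzaldehyde; 4 1-(benzyloxy)-4-ethynylbenzene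
Product: 6 rac-1-[2,4-bis(benzyloxy)-6-(methoxymethoxy)phenyl]-3-[4-(benzyloxy)phenyl]prop-2-yn-1-ol, via lithium acetylide 5 (not isolated)
Conditions: 4, n-BuLi, THF, −78 °C; then 3, −78 °C to 0 °C; H2O
Reagents that add atoms: none
Why: 1,2-addition of a lithium acetylide to an aldehyde forms the C3–C4 bond; the carbinol centre is racemic and disappears in the next step.

**Step 4**
Reactants: 6 rac-propargylic alcohol
Product: 7 1-[2,4-bis(benzyloxy)-6-(methoxymethoxy)phenyl]-3-[4-(benzyloxy)phenyl]prop-2-yn-1-one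
Conditions: MnO2 (excess), CH2Cl2, rt
Reagents that add atoms: none
Why: MnO2 oxidation of a benzylic and propargylic alcohol gives the ynone without touching the ethers or the acetal.

**Step 5**
Reactants: 7 ynone
Product: 8 (Z)-1-[2,4-bis(benzyloxy)-6-(methoxymethoxy)phenyl]-3-[4-(benzyloxy)phenyl]-3-(4,4,5,5-tetramethyl-1,3,2-dioxaborolan-2-yl)prop-2-en-1-one
Conditions: B2pin2 (1.1 equiv), CuCl (5 mol%), Xantphos (5 mol%), NaOt-Bu (10 mol%), MeOH (2 equiv), THF, rt
Reagents that add atoms: bis(pinacolato)diboron, CC1(C)OB(OC1(C)C)B1OC(C)(C)C(C)(C)O1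
Why: copper-catalysed conjugate borylation of an ynone; the copper boryl adds syn across the triple bond with boron on the β-carbon and methanol protonates the α-carbon with retention, which should place boron trans to the carbonyl group (Z).

**Step 6**
Reactants: 9 kaempferol
Product: 10 3,5,7-tris(benzyloxy)-2-[4-(benzyloxy)phenyl]-4H-chromen-4-one
Conditions: BnBr (6 equiv), K2CO3 (8 equiv), n-Bu4NI (cat.), DMF, 80 °C
Reagents that add atoms: benzyl bromide, BrCc1ccccc1
Why: exhaustive Williamson benzylation; the chelated 5-OH reacts last and needs the excess of reagent and heat.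

**Step 7**
Reactants: 10 tetra-O-benzylkaempferol
Product: 11 3,5,7-tris(benzyloxy)-2-[4-(benzyloxy)phenyl]-8-iodo-4H-chromen-4-one
Conditions: NIS (1.05 equiv), TFA (cat.), CH2Cl2–MeCN, 0 °C to rt, dark
Reagents that add atoms: N-iodosuccinimide, O=C1CCC(=O)N1I
Why: electrophilic aromatic iodination; with O5 alkylated, C8 (ortho to O1 and O7, para to O5) is the most nucleophilic and less hindered position of the flavonol benzo ring, C6 lies between two benzyloxy groups, and the 2-aryl ring is deactivated by conjugation to the pyranone.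

**Step 8**
Reactants: 8 (Z)-β-boryl enone; 11 8-iodo-tetra-O-benzylkaempferol
Product: 12 (E)-1-[2,4-bis(benzyloxy)-6-(methoxymethoxy)phenyl]-3-[4-(benzyloxy)phenyl]-3-{3,5,7-tris(benzyloxy)-2-[4-(benzyloxy)phenyl]-4-oxo-4H-chromen-8-yl}prop-2-en-1-one
Conditions: Pd(OAc)2 (5 mol%), SPhos (10 mol%), K3PO4 (3 equiv), toluene–H2O (10:1), 80 °C
Reagents that add atoms: none
Why: Suzuki–Miyaura coupling forms the C2–C8' bond; the bulky biaryl phosphine supports oxidative addition of the di-ortho-substituted aryl iodide to zerovalent palladium and transmetalation of the alkenyl boronate, and the alkene geometry is retained, so the flavonol ends up trans to the carbonyl group (E).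

**Step 9**
Reactants: 12 (E)-enone methoxymethyl ether
Product: 13 (E)-1-[2,4-bis(benzyloxy)-6-hydroxyphenyl]-3-[4-(benzyloxy)phenyl]-3-{3,5,7-tris(benzyloxy)-2-[4-(benzyloxy)phenyl]-4-oxo-4H-chromen-8-yl}prop-2-en-1-one
Conditions: aq. HCl (3 M, cat.), THF–MeOH, rt; prompt work-up with NaHCO3
Reagents that add atoms: none
Why: acid-catalysed acetal cleavage (transacetalization to dimethoxymethane) removes the only acetal present; benzyl ethers withstand dilute HCl at room temperature and acid-promoted ring closure of the congested enone is expected to be slow, so the free 2'-hydroxy enone should be isolable.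

**Step 10**
Reactants: 13 (E)-β,β-diaryl 2'-hydroxychalcone
Product: 14 (R)-5,7-bis(benzyloxy)-2-[4-(benzyloxy)phenyl]-2-{3,5,7-tris(benzyloxy)-2-[4-(benzyloxy)phenyl]-4-oxo-4H-chromen-8-yl}chroman-4-one
Conditions: quinidine- or quinine-derived 3,5-bis(trifluoromethyl)phenyl squaramide (10 mol%, the appropriate pseudoenantiomer for (R)-14), 4 Å MS, toluene, −20 °C to 0 °C
Reagents that add atoms: none
Why: Proposed new method: the quinuclidine nitrogen of the catalyst deprotonates the chelated 2'-OH while the two squaramide N–H bonds bind the enone carbonyl, the phenoxide adds to the β-carbon and the enol is protonated at C3; the closest known reaction type is the organocatalytic asymmetric intramolecular oxa-Michael cyclization of 2'-hydroxychalcones to flavanones, which has not been shown for a β,β-diaryl enone that gives a fully substituted C2. Ring C closes in the 6-endo-trig mode by forming O1–C2. The configuration at C2 is controlled by the catalyst, which presents one face of the β-carbon of the geometrically pure (E)-enone to the bound phenoxide and can tell the flat 4-benzyloxyphenyl group from the flavonol ring that stands perpendicular to the alkene. The step needs kinetic control, because ring opening by retro-oxa-Michael reaction would erode the enantiomeric purity; low temperature, a non-polar solvent and work-up as soon as 13 is consumed are meant to secure it. Chemoselectivity rests on the substrate: 13 has a single free phenol, O7' is benzylated and cannot add to the C4 carbonyl, and the two ortho oxygens twist the flavonol ring out of conjugation so that the enone stays electrophilic.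

**Step 11**
Reactants: 14 (R)-chromanone
Product: 15 (R)-5,7-bis(benzyloxy)-2-[4-(benzyloxy)phenyl]-2-{3,5,7-tris(benzyloxy)-2-[4-(benzyloxy)phenyl]-4-oxo-4H-chromen-8-yl}-4-(trimethylsilyloxy)-2H-chromene
Conditions: TMSOTf (1.5 equiv), Et3N (3 equiv), CH2Cl2, −78 °C to 0 °C
Reagents that add atoms: trimethylsilyl trifluoromethanesulfonate, C[Si](C)(C)OS(=O)(=O)C(F)(F)F
Why: soft enolization with a silyl triflate and a tertiary amine gives the silyl enol ether at C3–C4, the only enolizable site, without a free enolate that could open ring C by β-elimination and endanger C2.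

**Step 12**
Reactants: 15 silyl enol ether
Product: 17 (2R)-5,7-bis(benzyloxy)-2-[4-(benzyloxy)phenyl]-3-hydroxy-2-{3,5,7-tris(benzyloxy)-2-[4-(benzyloxy)phenyl]-4-oxo-4H-chromen-8-yl}chroman-4-one (mixture of C3 epimers), via silyloxy epoxide 16 (not isolated)
Conditions: DMDO (1.1 equiv, acetone), CH2Cl2, −78 °C to −20 °C; then aq. citric acid, THF, 0 °C
Reagents that add atoms: dimethyldioxirane, CC1(C)OO1
Why: Rubottom oxidation; the electron-rich silyl enol ether should be epoxidized much faster than the flavonol alkene or the benzyl ethers, mild acid opens the silyloxy epoxide to the α-hydroxy ketone, and the configuration at C3 is of no consequence because the centre is oxidized in the next step.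

**Step 13**
Reactants: 17 α-hydroxy ketone
Product: 18 (R)-5,7-bis(benzyloxy)-2-[4-(benzyloxy)phenyl]-2-{3,5,7-tris(benzyloxy)-2-[4-(benzyloxy)phenyl]-4-oxo-4H-chromen-8-yl}chromane-3,4-dione
Conditions: Dess–Martin periodinane (1.5 equiv), CH2Cl2, 0 °C to rt
Reagents that add atoms: none
Why: Dess–Martin oxidation of the acyloin to the 1,2-diketone under nearly neutral conditions; with no hydrogen left on C3, ring C can no longer open by β-elimination and C2 is secured.

**Step 14**
Reactants: 18 heptabenzyl 3,4-dione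
Product: 20 target hemiketal (C2 R, C3 S in chromanone numbering; ring F cis-fused, 3-OH cis to the 4-hydroxyphenyl group on C2), via heptahydroxy dione 19 (not isolated)
Conditions: H2 (1 atm), 10% Pd/C, THF–EtOAc, rt
Reagents that add atoms: none
Why: hydrogenolysis of the seven aryl benzyl ethers over Pd/C; the freed O7' adds to the electrophilic C3 ketone in a 5-exo-trig hemiketalization, and because ring F is tethered through C8' on C2 it can only be cis-fused, so C2 dictates the configuration of C3.

**Compound list**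
1 | 2,4,6-trihydroxybenzaldehyde | O=Cc1c(O)cc(O)cc1O | starting material
2 | 2,4-bis(benzyloxy)-6-hydroxybenzaldehyde | O=Cc1c(O)cc(OCc6ccccc6)cc1OCc6ccccc6 | intermediate
3 | 2,4-bis(benzyloxy)-6-(methoxymethoxy)benzaldehyde | O=Cc1c(OCOC)cc(OCc6ccccc6)cc1OCc6ccccc6 | intermediate
4 | 1-(benzyloxy)-4-ethynylbenzene | C#Cc1ccc(OCc6ccccc6)cc1 | starting material
5 | lithium [4-(benzyloxy)phenyl]acetylide (formed in the flask) | [Li]C#Cc1ccc(OCc6ccccc6)cc1 | intermediate
6 | rac-1-[2,4-bis(benzyloxy)-6-(methoxymethoxy)phenyl]-3-[4-(benzyloxy)phenyl]prop-2-yn-1-ol | OC(C#Cc1ccc(OCc6ccccc6)cc1)c1c(OCOC)cc(OCc6ccccc6)cc1OCc6ccccc6 | intermediate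
7 | 1-[2,4-bis(benzyloxy)-6-(methoxymethoxy)phenyl]-3-[4-(benzyloxy)phenyl]prop-2-yn-1-one | O=C(C#Cc1ccc(OCc6ccccc6)cc1)c1c(OCOC)cc(OCc6ccccc6)cc1OCc6ccccc6 | intermediate
8 | (Z)-1-[2,4-bis(benzyloxy)-6-(methoxymethoxy)phenyl]-3-[4-(benzyloxy)phenyl]-3-(4,4,5,5-tetramethyl-1,3,2-dioxaborolan-2-yl)prop-2-en-1-one | O=C(/C=C(/B1OC(C)(C)C(C)(C)O1)c1ccc(OCc6ccccc6)cc1)c1c(OCOC)cc(OCc6ccccc6)cc1OCc6ccccc6 | intermediate
9 | kaempferol | O=c1c(O)c(-c2ccc(O)cc2)oc2cc(O)cc(O)c12 | starting material
10 | 3,5,7-tris(benzyloxy)-2-[4-(benzyloxy)phenyl]-4H-chromen-4-one | O=c1c(OCc6ccccc6)c(-c2ccc(OCc6ccccc6)cc2)oc2cc(OCc6ccccc6)cc(OCc6ccccc6)c12 | intermediate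
11 | 3,5,7-tris(benzyloxy)-2-[4-(benzyloxy)phenyl]-8-iodo-4H-chromen-4-one | O=c1c(OCc6ccccc6)c(-c2ccc(OCc6ccccc6)cc2)oc2c(I)c(OCc6ccccc6)cc(OCc6ccccc6)c12 | intermediate
12 | (E)-1-[2,4-bis(benzyloxy)-6-(methoxymethoxy)phenyl]-3-[4-(benzyloxy)phenyl]-3-{3,5,7-tris(benzyloxy)-2-[4-(benzyloxy)phenyl]-4-oxo-4H-chromen-8-yl}prop-2-en-1-one | O=C(/C=C(/c1c(OCc6ccccc6)cc(OCc6ccccc6)c2c(=O)c(OCc6ccccc6)c(-c3ccc(OCc6ccccc6)cc3)oc12)c1ccc(OCc6ccccc6)cc1)c1c(OCOC)cc(OCc6ccccc6)cc1OCc6ccccc6 | intermediate
13 | (E)-1-[2,4-bis(benzyloxy)-6-hydroxyphenyl]-3-[4-(benzyloxy)phenyl]-3-{3,5,7-tris(benzyloxy)-2-[4-(benzyloxy)phenyl]-4-oxo-4H-chromen-8-yl}prop-2-en-1-one (precursor of the key step) | O=C(/C=C(/c1c(OCc6ccccc6)cc(OCc6ccccc6)c2c(=O)c(OCc6ccccc6)c(-c3ccc(OCc6ccccc6)cc3)oc12)c1ccc(OCc6ccccc6)cc1)c1c(O)cc(OCc6ccccc6)cc1OCc6ccccc6 | intermediate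
14 | (R)-5,7-bis(benzyloxy)-2-[4-(benzyloxy)phenyl]-2-{3,5,7-tris(benzyloxy)-2-[4-(benzyloxy)phenyl]-4-oxo-4H-chromen-8-yl}chroman-4-one (product of the key step) | O=C1C[C@@](c2ccc(OCc6ccccc6)cc2)(c2c(OCc6ccccc6)cc(OCc6ccccc6)c3c(=O)c(OCc6ccccc6)c(-c4ccc(OCc6ccccc6)cc4)oc23)Oc2cc(OCc6ccccc6)cc(OCc6ccccc6)c12 | intermediate
15 | C3–C4 trimethylsilyl enol ether of 14, (R)-4-(trimethylsilyloxy)-2H-chromene | C[Si](C)(C)OC1=C[C@@](c2ccc(OCc6ccccc6)cc2)(c2c(OCc6ccccc6)cc(OCc6ccccc6)c3c(=O)c(OCc6ccccc6)c(-c4ccc(OCc6ccccc6)cc4)oc23)Oc2cc(OCc6ccccc6)cc(OCc6ccccc6)c12 | intermediate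
16 | 3,4-epoxide of 15 (4-silyloxy oxirane, C2 R, C3 and C4 undefined; formed in the flask) | C[Si](C)(C)OC12OC1[C@@](c3ccc(OCc6ccccc6)cc3)(c3c(OCc6ccccc6)cc(OCc6ccccc6)c4c(=O)c(OCc6ccccc6)c(-c5ccc(OCc6ccccc6)cc5)oc34)Oc1cc(OCc6ccccc6)cc(OCc6ccccc6)c21 | intermediate
17 | (2R)-3-hydroxy derivative of 14 (mixture of C3 epimers) | O=C1C(O)[C@@](c2ccc(OCc6ccccc6)cc2)(c2c(OCc6ccccc6)cc(OCc6ccccc6)c3c(=O)c(OCc6ccccc6)c(-c4ccc(OCc6ccccc6)cc4)oc23)Oc2cc(OCc6ccccc6)cc(OCc6ccccc6)c12 | intermediate
18 | (R)-5,7-bis(benzyloxy)-2-[4-(benzyloxy)phenyl]-2-{3,5,7-tris(benzyloxy)-2-[4-(benzyloxy)phenyl]-4-oxo-4H-chromen-8-yl}chromane-3,4-dione | O=C1C(=O)[C@@](c2ccc(OCc6ccccc6)cc2)(c2c(OCc6ccccc6)cc(OCc6ccccc6)c3c(=O)c(OCc6ccccc6)c(-c4ccc(OCc6ccccc6)cc4)oc23)Oc2cc(OCc6ccccc6)cc(OCc6ccccc6)c12 | intermediate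
19 | (R)-5,7-dihydroxy-2-(4-hydroxyphenyl)-2-[3,5,7-trihydroxy-2-(4-hydroxyphenyl)-4-oxo-4H-chromen-8-yl]chromane-3,4-dione (formed in the flask) | O=C1C(=O)[C@@](c2ccc(O)cc2)(c2c(O)cc(O)c3c(=O)c(O)c(-c4ccc(O)cc4)oc23)Oc2cc(O)cc(O)c12 | intermediate
20 | CNP0314633.1: (2R,3S)-3,5,7-trihydroxy-2-(4-hydroxyphenyl)chroman-4-one with C2 bonded to C8' and C3 bonded to O7' of a kaempferol unit (cis-fused furan ring F) | O=C1c2c(O)cc(O)cc2O[C@]2(c3ccc(O)cc3)c3c(cc(O)c4c(=O)c(O)c(-c5ccc(O)cc5)oc34)O[C@]12O | target

**Count**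
Total steps: 14. Longest linear sequence: 12 steps (steps 1–5 and 8–14); steps 6–7 form the two-step branch to iodide 11.

**Steps most likely to fail**

Step 10. Facial discrimination at the crowded β-carbon may be poor, closure may be slow, or the enantiomeric purity may erode through reversible ring opening. The fallback sets out from 13 and closes ring C without stereocontrol under the classical chalcone-to-flavanone conditions (NaOAc, EtOH, reflux). This gives racemic 5,7-bis(benzyloxy)-2-[4-(benzyloxy)phenyl]-2-{3,5,7-tris(benzyloxy)-2-[4-(benzyloxy)phenyl]-4-oxo-4H-chromen-8-yl}chroman-4-one F1. The enantiomers are separated by preparative HPLC on a polysaccharide chiral stationary phase, and the (R)-enantiomer is 14, where the route is rejoined. The unwanted (S)-chromanone F2 is returned to the same basic conditions, where ring opening and reclosure should regenerate F1 for another resolution cycle.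

Step 8. Transmetalation between the di-ortho-substituted aryl palladium species and the congested alkenyl boronate may be slow, so that protodeboronation or loss of alkene geometry competes. The fallback sets out from ynone 7 and iodide 11 and joins them by a reductive Heck (Cacchi) hydroarylation (Pd(OAc)2, HCO2H, Et3N, DMF, 40–60 °C). The aryl palladium species adds syn across the triple bond with the aryl group on the β-carbon, and formate replaces palladium by hydrogen with retention. The same (E)-enone 12 should result, where the route is rejoined; this fallback makes no compound outside the list (F0).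

Step 14. The C3 ketone of the vicinal dione may be partly reduced before O7' is freed, or the doubly benzylic C2–O1 bond may be cleaved on the catalyst. The fallback sets out from 18 and removes the benzyl groups without a reductant (BCl3, pentamethylbenzene as cation scavenger, CH2Cl2, −78 °C; aqueous work-up). This should give 19, which closes to 20, where the route ends; this fallback makes no compound outside the list (F0).

**Further compounds**
F1 | step 10 | racemic 5,7-bis(benzyloxy)-2-[4-(benzyloxy)phenyl]-2-{3,5,7-tris(benzyloxy)-2-[4-(benzyloxy)phenyl]-4-oxo-4H-chromen-8-yl}chroman-4-one | O=C1CC(c2ccc(OCc6ccccc6)cc2)(c2c(OCc6ccccc6)cc(OCc6ccccc6)c3c(=O)c(OCc6ccccc6)c(-c4ccc(OCc6ccccc6)cc4)oc23)Oc2cc(OCc6ccccc6)cc(OCc6ccccc6)c12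
F2 | step 10 | (S)-5,7-bis(benzyloxy)-2-[4-(benzyloxy)phenyl]-2-{3,5,7-tris(benzyloxy)-2-[4-(benzyloxy)phenyl]-4-oxo-4H-chromen-8-yl}chroman-4-one | O=C1C[C@](c2ccc(OCc6ccccc6)cc2)(c2c(OCc6ccccc6)cc(OCc6ccccc6)c3c(=O)c(OCc6ccccc6)c(-c4ccc(OCc6ccccc6)cc4)oc23)Oc2cc(OCc6ccccc6)cc(OCc6ccccc6)c12
F0 | step 8 | none | none
F0 | step 14 | none | none
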